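**Assumption:** eudesmane numbering (C1–C15) is used for the decalin and primed numbers for the acid; α/β mean below/above the ring plane with the C10 methyl β. Read this way the target is 3α-acyloxy-4β-hydroxy-5α-H, i.e. (3R,4R,5R,10R,2′S,3′S).

## Retrosynthetic overview

1. Target ⇒ singlet-oxygen ene reaction (O2, hν) of the 7(11)-en-8-one: the last step makes the C11–O bond and moves the alkene to C6=C7.
2. C8=O ⇒ anodic allylic C–H oxidation of the 7(11)-alkene, which comes from the isopropenyl compound by hydrogen-atom-transfer isomerisation.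
3. Ester ⇒ 3α,4β-diol + acetonide-protected (2S,3S)-2,3-dihydroxy-2-methylbutanoic acid; diol ⇒ α-epoxidation and trans-diaxial hydrolysis of 7-epi-α-selinene.
4. Decalin ⇒ Robinson annulation of (S)-carvone-derived dihydrocarvone with ethyl vinyl ketone: ring B is bought, ring A is annulated second; the C7 centre controls C10 and is erased later.
5. Acid ⇒ L-lactamide: 2-furyl ketone, chelation-controlled MeMgBr addition, acetonide, furan → CO2H.

## Route

Step 1
Reactants: 1 (S)-(+)-carvone
Product: 2 (2S,5S)-2-methyl-5-(prop-1-en-2-yl)cyclohexan-1-one [(−)-trans-dihydrocarvone; a little 2R epimer is carried along]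
Conditions: LiBH(s-Bu)3 (1.05 equiv), THF, −78 °C; then H2O
Reagents that add atoms: none
Why: Conjugate (1,4-) hydride reduction of the enone; the bought isopropenyl-bearing centre is untouched and the C2 epimers converge in step 2.

Step 2
Reactants: 2 (−)-dihydrocarvone; 3 ethyl vinyl ketone (pent-1-en-3-one)
Product: 5 (4aS,7S)-1,4a-dimethyl-7-(prop-1-en-2-yl)-4,4a,5,6,7,8-hexahydronaphthalen-2(3H)-one [10β-methyl-7α-isopropenyl-eudesma-4,11-dien-3-one], via Michael diketone 4 (not isolated)
Conditions: KOH (0.2 equiv), EtOH, −10 → 0 °C; then KOH (1 equiv), reflux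
Reagents that add atoms: none
Why: Robinson annulation (Michael addition of the more substituted enolate, then aldol condensation): axial alkylation puts the new C10–C1 bond cis to the equatorial isopropenyl group, so the bought C7 centre sets the quaternary C10 centre (methyl trans to isopropenyl, the 10-epi-cyperone series).

Step 3
Reactants: 5 enone
Product: 7 5α-H-7α-isopropenyl-10β-methyl-eudesma-3,11-dien-3-yl trifluoromethanesulfonate, via lithium enolate 6 (not isolated)
Conditions: Li (2.2 equiv), t-BuOH (1 equiv), NH3(l)/THF, −78 °C; evaporate NH3; PhNTf2 (1.1 equiv), THF, 0 °C → rt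
Reagents that add atoms: N-phenylbis(trifluoromethanesulfonimide), O=S(=O)(N(c1ccccc1)S(=O)(=O)C(F)(F)F)C(F)(F)F
Why: Dissolving-metal (Birch-type) enone reduction: the C5 carbanion is protonated axially, anti to the angular methyl, giving the trans ring fusion (5α-H), and the regiodefined C3–C4 enolate is trapped as the enol triflate.

Step 4
Reactants: 7 enol triflate
Product: 8 5α-H-7α-isopropenyl-10β-methyl-eudesma-3,11-diene (7-epi-α-selinene)
Conditions: Pd(OAc)2 (5 mol %), PPh3 (10 mol %), HCO2H (2 equiv), n-Bu3N (3 equiv), DMF, 60 °C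
Reagents that add atoms: none
Why: Palladium-catalysed formate reduction of an enol triflate (oxidative addition, formate-to-hydride exchange, reductive elimination) gives the 3-ene without touching any stereocentre.

Step 5
Reactants: 8 7-epi-α-selinene
Product: 10 5α-H-7α-isopropenyl-10β-methyl-eudesm-11-ene-3α,4β-diol, via 3α,4α-epoxide 9 (not isolated)
Conditions: mCPBA (1.0 equiv), CH2Cl2, −20 °C; then THF/H2O, HClO4 (cat.), 0 °C → rt
Reagents that add atoms: mCPBA (3-chloroperbenzoic acid), O=C(OO)c1cccc(Cl)c1; water, O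
Why: Prilezhaev epoxidation of the more electron-rich trisubstituted 3-ene from the α face (anti to the axial C10 methyl), then acid-catalysed trans-diaxial (Fürst–Plattner) opening by water at tertiary C4 with inversion, which sets C3 (α-O) and C4 (β-OH).

Step 6
Reactants: 11 (S)-2-hydroxy-N,N-dimethylpropanamide (L-lactic acid dimethylamide)
Product: 12 (S)-1-(furan-2-yl)-2-hydroxypropan-1-one
Conditions: furan (2.5 equiv), n-BuLi (2.2 equiv), THF, 0 °C; add 11, −78 → 0 °C; then H2O
Reagents that add atoms: 2-furyllithium, [Li]c1ccco1 (made in the flask from furan, c1ccoc1, and n-BuLi)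
Why: Nucleophilic acyl substitution of a tertiary amide by an organolithium: the tetrahedral adduct collapses only on work-up (no over-addition), and the lactate centre is protected from enolisation as its lithium alkoxide.

Step 7
Reactants: 12 furyl hydroxy ketone
Product: 13 (2S,3S)-2-(furan-2-yl)butane-2,3-diol
Conditions: MeMgBr (3 equiv), THF, −78 → −20 °C; then H2O
Reagents that add atoms: methylmagnesium bromide, C[Mg]Br
Why: Chelation-controlled Grignard addition (Cram cyclic model): the magnesium alkoxide and the carbonyl form a five-membered chelate and methyl adds on the face anti to the C3 methyl, so the bought lactate centre sets the tertiary centre.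

Step 8
Reactants: 13 furyl diol
Product: 14 (4S,5S)-4-(furan-2-yl)-2,2,4,5-tetramethyl-1,3-dioxolane
Conditions: 2-methoxypropene (2 equiv), PPTS (5 mol %), CH2Cl2, 0 °C
Reagents that add atoms: 2-methoxypropene, COC(C)=C
Why: Acid-catalysed acetal formation under conditions mild enough for the acid-sensitive tertiary furyl carbinol; no stereocentre is touched.

Step 9
Reactants: 14 furyl acetonide
Product: 15 (4S,5S)-2,2,4,5-tetramethyl-1,3-dioxolane-4-carboxylic acid
Conditions: RuCl3·xH2O (5 mol %), NaIO4 (8–10 equiv), EtOAc/MeCN/H2O, rt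
Reagents that add atoms: sodium periodate, [Na+].[O-]I(=O)(=O)=O; water, O
Why: RuO4 oxidative degradation of the furan ring unmasks it as the carboxylic acid; both stereocentres are non-epimerisable.

Step 10
Reactants: 10 3α,4β-diol; 15 acetonide acid
Product: 17 3α-ester of 10 with acid 15 (4β-OH free, 7α-isopropenyl), via Yamaguchi mixed anhydride 16 (not isolated)
Conditions: 15, 2,4,6-Cl3C6H2COCl (1.2 equiv), Et3N (1.5 equiv), THF, rt; then 10, DMAP (2 equiv), toluene, 80 °C
Reagents that add atoms: none
Why: Yamaguchi esterification: the mixed anhydride acylates the only secondary hydroxyl (axial 3α-OH) and leaves the tertiary 4β-OH free; no stereocentre is touched.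

Step 11
Reactants: 17 isopropenyl ester
Product: 18 the 7(11)-ene (7-isopropylidene) isomer of 17
Conditions: chlorocobalt complex of N,N′-bis(3,5-di-tert-butylsalicylidene)ethane-1,2-diamine, C32H46ClCoN2O2 (trivalent cobalt, 5 mol %), PhSiH3 (6 mol %), benzene, rt
Reagents that add atoms: none
Why: Cobalt-hydride hydrogen-atom-transfer alkene isomerisation: reversible H-atom addition to the isopropenyl CH2 gives the tertiary C11 radical, and loss of the C7 hydrogen gives the tetrasubstituted alkene, which is too hindered to react further; the C7 centre is erased here after doing its work.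

Step 12
Reactants: 18 7(11)-ene ester
Product: 20 the 7(11)-en-8-one (acetonide still in place), via allylic tert-butyl peroxide 19 (not isolated)
Conditions: undivided cell, reticulated vitreous carbon anode and cathode, constant current 10 mA (about 4 F/mol); N-hydroxytetrachlorophthalimide (20 mol %), pyridine (2 equiv), t-BuOOH (1.5 equiv), LiClO4 (0.1 M), acetone, rt
Reagents that add atoms: tert-butyl hydroperoxide, CC(C)(C)OO
Why: Proposed new method: N-oxyl-mediated anodic allylic C–H oxygenation is established for endocyclic di- and trisubstituted alkenes but not for an exocyclic tetrasubstituted isopropylidene alkene. The anodically formed tetrachlorophthalimide N-oxyl should abstract the axial 8β-hydrogen, which is aligned with the π bond and less shielded than 6β-H (syn-axial to both the 4β-OH and the C10 methyl). The allyl radical is then captured by t-BuOO• at the secondary terminus C8, and base-induced loss of t-BuOH gives the pulegone-type C8 ketone. The closest known reaction type is electrochemical allylic oxidation of cyclic terpene alkenes to enones (valencene to nootkatone).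

Step 13
Reactants: 20 acetonide enone
Product: 21 3α-[(2S,3S)-2,3-dihydroxy-2-methylbutanoyloxy]-4β-hydroxy-5α-H-eudesm-7(11)-en-8-one
Conditions: TFA/H2O (9:1), 0 °C, 30 min
Reagents that add atoms: none
Why: Acid-catalysed acetal hydrolysis; the hindered ester, the tertiary C4 alcohol (deactivated by the vicinal acyloxy group) and the isopropylidene ketone survive brief cold acid.

Step 14
Reactants: 21 isopropylidene ketone
Product: 23 CNP0124456.1 (target), via tertiary hydroperoxide 22 (not isolated)
Conditions: O2, tetraphenylporphyrin (1 mol %), white LED, CH2Cl2, 0 °C; then PPh3 (1.2 equiv), rt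
Reagents that add atoms: oxygen, O=O
Why: Schenck ene reaction of photosensitised singlet oxygen with the s-cis α-isopropylidene ketone: oxygen bonds to C11 and hydrogen is taken from C6 (the alkyl group geminal to the carbonyl, as with pulegone), so the alkene moves to C6=C7 in conjugation with C8=O; PPh3 reduces the hydroperoxide and C5 is not touched.

## Compound list

1 | (S)-(+)-carvone | CC1=CC[C@@H](CC1=O)C(C)=C | starting material
2 | (2S,5S)-2-methyl-5-(prop-1-en-2-yl)cyclohexan-1-one | C[C@H]1CC[C@@H](CC1=O)C(C)=C | intermediate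
3 | ethyl vinyl ketone | C=CC(=O)CC | starting material
4 | (2S,5S)-2-methyl-2-(3-oxopentyl)-5-(prop-1-en-2-yl)cyclohexan-1-one | CCC(=O)CC[C@]1(C)CC[C@H](C(C)=C)CC1=O | intermediate
5 | (4aS,7S)-1,4a-dimethyl-7-(prop-1-en-2-yl)-4,4a,5,6,7,8-hexahydronaphthalen-2(3H)-one | O=C1CC[C@]2(C)CC[C@H](C(C)=C)CC2=C1C | intermediate
6 | lithium 5α-H-7α-isopropenyl-10β-methyl-eudesma-3,11-dien-3-olate | [Li]OC1=C(C)[C@@H]2C[C@@H](C(C)=C)CC[C@@]2(C)CC1 | intermediate
7 | 5α-H-7α-isopropenyl-10β-methyl-eudesma-3,11-dien-3-yl triflate | O=S(=O)(OC1=C(C)[C@@H]2C[C@@H](C(C)=C)CC[C@@]2(C)CC1)C(F)(F)F | intermediate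
8 | 7-epi-α-selinene (5α-H, 7α-isopropenyl, 10β-methyl) | CC1=CCC[C@]2(C)CC[C@H](C(C)=C)C[C@@H]12 | intermediate
9 | 3α,4α-epoxy-7-epi-eudesm-11-ene | C[C@@]12O[C@@H]1CC[C@]3(C)CC[C@H](C(C)=C)C[C@@H]23 | intermediate
10 | 7-epi-eudesm-11-ene-3α,4β-diol | O[C@@H]1CC[C@]2(C)CC[C@H](C(C)=C)C[C@H]2[C@@]1(C)O | intermediate
11 | (S)-2-hydroxy-N,N-dimethylpropanamide | C[C@H](O)C(=O)N(C)C | starting material
12 | (S)-1-(furan-2-yl)-2-hydroxypropan-1-one | C[C@H](O)C(=O)c1ccco1 | intermediate
13 | (2S,3S)-2-(furan-2-yl)butane-2,3-diol | C[C@H](O)[C@](C)(O)c1ccco1 | intermediate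
14 | (4S,5S)-4-(furan-2-yl)-2,2,4,5-tetramethyl-1,3-dioxolane | C[C@@H]1OC(C)(C)O[C@]1(C)c1ccco1 | intermediate
15 | (4S,5S)-2,2,4,5-tetramethyl-1,3-dioxolane-4-carboxylic acid | C[C@@H]1OC(C)(C)O[C@]1(C)C(=O)O | intermediate
16 | mixed anhydride of 15 with 2,4,6-trichlorobenzoic acid | C[C@@H]1OC(C)(C)O[C@]1(C)C(=O)OC(=O)c1c(Cl)cc(Cl)cc1Cl | intermediate
17 | 3α-ester of diol 10 with acid 15 (7α-isopropenyl) | C[C@@H]1OC(C)(C)O[C@]1(C)C(=O)O[C@@H]1CC[C@]2(C)CC[C@H](C(C)=C)C[C@H]2[C@@]1(C)O | intermediate
18 | 7(11)-ene isomer of 17 | C[C@@H]1OC(C)(C)O[C@]1(C)C(=O)O[C@@H]1CC[C@]2(C)CCC(=C(C)C)C[C@H]2[C@@]1(C)O | intermediate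
19 | 8β-(tert-butylperoxy) derivative of 18 | C[C@@H]1OC(C)(C)O[C@]1(C)C(=O)O[C@@H]1CC[C@]2(C)C[C@@H](OOC(C)(C)C)C(=C(C)C)C[C@H]2[C@@]1(C)O | intermediate
20 | 7(11)-en-8-one acetonide ester | C[C@@H]1OC(C)(C)O[C@]1(C)C(=O)O[C@@H]1CC[C@]2(C)CC(=O)C(=C(C)C)C[C@H]2[C@@]1(C)O | intermediate
21 | 3α-[(2S,3S)-2,3-dihydroxy-2-methylbutanoyloxy]-4β-hydroxy-eudesm-7(11)-en-8-one | C[C@H](O)[C@](C)(O)C(=O)O[C@@H]1CC[C@]2(C)CC(=O)C(=C(C)C)C[C@H]2[C@@]1(C)O | intermediate
22 | 11-hydroperoxy-6-en-8-one | C[C@H](O)[C@](C)(O)C(=O)O[C@@H]1CC[C@]2(C)CC(=O)C(C(C)(C)OO)=C[C@H]2[C@@]1(C)O | intermediate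
23 | CNP0124456.1 | C[C@H](O)[C@](C)(O)C(=O)O[C@@H]1CC[C@]2(C)CC(=O)C(C(C)(C)O)=C[C@H]2[C@@]1(C)O | target

## Totals and risks

Total step count: 14 (steps 1–5 and 10–14 on the decalin line, steps 6–9 for the acid).
Longest linear sequence: 10 steps, from (S)-carvone (steps 1–5, 10–14).

**Step 12 (proposed new anodic oxidation).** The risks are attack at C6 or at the methyl groups, or coupling of the allyl radical at C11. The fallback uses known chemistry and sets out from 18. SeO2 (0.5 equiv) with t-BuOOH in CH2Cl2 at rt effects an ene/[2,3]-sigmatropic allylic hydroxylation (ring CH2 preferred over CH3, the less hindered C8 over C6) to give the 8β-hydroxy-7(11)-ene ester F1. Dess–Martin periodinane then oxidises it, coming back to the route at 20.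

**Step 10 (esterification).** The axial 3α-OH sits next to a tertiary carbinol and the acid is α-quaternary, so acyl transfer may stall. The fallback sets out from diol 10 and makes the C3–O bond by substitution instead. MsCl/Et3N gives the 3α-mesylate F2. K2CO3/MeOH closes it (the 4β-alkoxide displaces the antiperiplanar mesylate) to the 3β,4β-epoxide F3. The caesium salt of 15 (Cs2CO3, DMF, 90 °C) opens F3 at secondary C3 from the α face (trans-diaxial); the double inversion restores the 3α-oxygen and comes back at 17.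

**Step 11 (isomerisation to a tetrasubstituted alkene).** Hydrogen-atom abstraction at the hindered C7 methine may be slow. The fallback sets out from 17 and uses ionic addition–elimination. HCl in Et2O/CH2Cl2 at −20 °C adds in the Markovnikov sense to give the 11-chloro (2-chloropropan-2-yl) ester F4. LiBr/Li2CO3 in DMF at 100 °C then eliminates HCl under thermodynamic control to the more substituted alkene, coming back at 18; recovered 17 is recycled.

Further compounds
F1 | step 12 | 8β-hydroxy-7(11)-ene ester (allylic alcohol of 18) | C[C@@H]1OC(C)(C)O[C@]1(C)C(=O)O[C@@H]1CC[C@]2(C)C[C@@H](O)C(=C(C)C)C[C@H]2[C@@]1(C)O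
F2 | step 10 | 3α-methanesulfonate of diol 10 | CS(=O)(=O)O[C@@H]1CC[C@]2(C)CC[C@H](C(C)=C)C[C@H]2[C@@]1(C)O
F3 | step 10 | 3β,4β-epoxy-7-epi-eudesm-11-ene | C[C@]12O[C@H]1CC[C@]3(C)CC[C@H](C(C)=C)C[C@@H]23
F4 | step 11 | 11-chloro (2-chloropropan-2-yl) analogue of 17 | C[C@@H]1OC(C)(C)O[C@]1(C)C(=O)O[C@@H]1CC[C@]2(C)CC[C@H](C(C)(C)Cl)C[C@H]2[C@@]1(C)O
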